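**Strategy.** The cyclohexene ring is opened at C1–C2: the vicinal oxygens at the quaternary C1 and at C2 are the retron of an α-ketol, and the chain C2–C3–C4–C5 with its threo C3/C4 oxygens is L-tartrate. A chiral triazolylidene turns the C2 aldehyde of an acyclic (Z)-enone aldehyde into an acyl anion equivalent that adds to the C1 ketone. One operation closes the six-membered ring, forms C1–C2 and sets the tertiary carbinol. The precursor 18 carries C3-OPMB, C4-OTBS and a PMB ether at C7, so both oxygens that end as benzoates are unmasked and acylated together after the ring is built.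

Key step: step 11

Remark on labels: C1 is the quaternary carbinol, C7 its CH2O carbon, C2 CHOH, C3 CHOBz, C4 the allylic CHOH, C5=C6 the alkene; β is the face of the three free hydroxyls. Compounds 19 and 20 are named with these locants.

Remark on the precursor: the C7 oxygen travels as a PMB ether, not as the final benzoate. An ester there would not survive the acetylide and aluminium hydride steps, would acidify the C7 hydrogens of the ketone, and could shift to the new tertiary alkoxide. The two chain ends of tartrate are told apart by a hydroxyl-directed ester reduction, and the C3 PMB ether is set by reductive opening of an acetal.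

Assumption: the acetal carbon of 4, 6, 7 and 14–16 and the carbinol carbon C1 of 15–17 are epimer mixtures that converge in steps 9 and 10. Their SMILES leave these centres open, as does that of the racemic ozonide 12.

Remark on intermediates: only stoichiometric species that persist between two operations of one step are numbered; catalyst-bound transients are described in words.

Step 1
Reactants: 1 diethyl L-tartrate
Product: 2 diethyl (2R,3R)-2-[(tert-butyldimethylsilyl)oxy]-3-hydroxybutanedioate
Conditions: TBSCl (1.0 equiv), imidazole, DMF, 0 °C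
Reagents that add atoms: tert-butyldimethylsilyl chloride, CC(C)(C)[Si](C)(C)Cl
Why: Silyl ether formation on a C2-symmetric diol whose hydroxyls are homotopic, so monosilylation can give only one compound and the second, now hindered hydroxyl reacts more slowly; this oxygen becomes C4-OTBS.

Step 2
Reactants: 2 diethyl (2R,3R)-2-[(tert-butyldimethylsilyl)oxy]-3-hydroxybutanedioate
Product: 3 ethyl (2R,3S)-2-[(tert-butyldimethylsilyl)oxy]-3,4-dihydroxybutanoate
Conditions: BH3·SMe2 (1.05 equiv), NaBH4 (5 mol %), THF, 0 °C → rt; then MeOH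
Reagents that add atoms: none
Why: Hydroxyl-directed borane reduction of an α-hydroxy ester, in which the free hydroxyl forms an alkoxyborane that delivers hydride through a five-membered chelate only to the ester next to it, so the C2 end becomes CH2OH while the C5 end stays an ester.

Step 3
Reactants: 3 ethyl (2R,3S)-2-[(tert-butyldimethylsilyl)oxy]-3,4-dihydroxybutanoate
Product: 4 ethyl (2R)-2-[(tert-butyldimethylsilyl)oxy]-2-[(4S)-2-(4-methoxyphenyl)-1,3-dioxolan-4-yl]acetate
Conditions: 4-MeOC6H4CH(OMe)2, pyridinium p-toluenesulfonate (cat.), CH2Cl2, rt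
Reagents that add atoms: 4-methoxybenzaldehyde dimethyl acetal, COC(OC)c1ccc(OC)cc1
Why: Acid-catalysed transacetalisation of a terminal 1,2-diol to the five-membered p-methoxybenzylidene acetal, which should outrun lactonisation onto the ester, spares the silyl ether, masks the C2 hydroxyl and stores the future C3 PMB ether.

Step 4
Reactants: 4 ethyl (2R)-2-[(tert-butyldimethylsilyl)oxy]-2-[(4S)-2-(4-methoxyphenyl)-1,3-dioxolan-4-yl]acetate; 5 dimethyl (1-diazo-2-oxopropyl)phosphonate
Product: 7 (4S)-4-[(1S)-1-[(tert-butyldimethylsilyl)oxy]prop-2-yn-1-yl]-2-(4-methoxyphenyl)-1,3-dioxolane, via aldehyde 6 (not isolated)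
Conditions: i-Bu2AlH (1.1 equiv), CH2Cl2, −78 °C; then MeOH, K2CO3, 5, −78 °C → rt
Reagents that add atoms: none
Why: Partial reduction of an α-oxygenated ester to the aldehyde through a stable aluminium hemiacetal, followed in the same flask by Ohira–Bestmann (Seyferth–Gilbert) homologation, which makes C5 the internal alkyne carbon and brings in C6 without touching the C4 stereocenter.

Step 5
Reactants: 8 allyl alcohol; 9 4-methoxybenzyl chloride
Product: 11 1-methoxy-4-[(prop-2-en-1-yloxy)methyl]benzene, via sodium prop-2-en-1-olate 10 (not isolated)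
Conditions: NaH, THF, 0 °C; then 9, Bu4NI (cat.), 0 °C → rt
Reagents that add atoms: none
Why: Williamson ether synthesis, in which the primary alkoxide displaces the benzylic chloride with iodide as nucleophilic catalyst.

Step 6
Reactants: 11 1-methoxy-4-[(prop-2-en-1-yloxy)methyl]benzene
Product: 13 2-[(4-methoxybenzyl)oxy]acetaldehyde, via ozonide 12 (not isolated)
Conditions: O3, CH2Cl2, −78 °C (Sudan Red 7B end point); then Me2S, −78 °C → rt
Reagents that add atoms: ozone, [O-][O+]=O
Why: Ozonolysis with reductive work-up, in which the terminal alkene reacts far faster than the anisyl ring at −78 °C and the dye marks the end point before the arene is attacked.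

Step 7
Reactants: 7 (4S)-4-[(1S)-1-[(tert-butyldimethylsilyl)oxy]prop-2-yn-1-yl]-2-(4-methoxyphenyl)-1,3-dioxolane; 13 2-[(4-methoxybenzyl)oxy]acetaldehyde
Product: 15 (5S)-5-[(tert-butyldimethylsilyl)oxy]-1-[(4-methoxybenzyl)oxy]-5-[(4S)-2-(4-methoxyphenyl)-1,3-dioxolan-4-yl]pent-3-yn-2-ol, via lithium acetylide 14 (not isolated)
Conditions: n-BuLi (1.05 equiv), THF, −78 °C; then 13, −78 °C; aq NH4Cl
Reagents that add atoms: none
Why: 1,2-Addition of a lithium acetylide to an aldehyde forms C6–C1 and brings in C7, and the C1 carbinol may arise as both epimers because it is oxidised to the ketone in step 10.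

Step 8
Reactants: 15 (5S)-5-[(tert-butyldimethylsilyl)oxy]-1-[(4-methoxybenzyl)oxy]-5-[(4S)-2-(4-methoxyphenyl)-1,3-dioxolan-4-yl]pent-3-yn-2-ol
Product: 16 (3Z,5S)-5-[(tert-butyldimethylsilyl)oxy]-1-[(4-methoxybenzyl)oxy]-5-[(4S)-2-(4-methoxyphenyl)-1,3-dioxolan-4-yl]pent-3-en-2-ol
Conditions: H2 (1 atm), Pd/CaCO3 poisoned with Pb(OAc)2, quinoline, EtOAc, rt
Reagents that add atoms: none
Why: Lindlar semihydrogenation, in which syn delivery of hydrogen on the lead-poisoned palladium surface gives the (Z)-alkene C5=C6 that the ring closure needs, while benzylic ethers and the acetal are not hydrogenolysed on this catalyst.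

Step 9
Reactants: 16 (3Z,5S)-5-[(tert-butyldimethylsilyl)oxy]-1-[(4-methoxybenzyl)oxy]-5-[(4S)-2-(4-methoxyphenyl)-1,3-dioxolan-4-yl]pent-3-en-2-ol
Product: 17 (2S,3S,4Z)-3-[(tert-butyldimethylsilyl)oxy]-2,7-bis[(4-methoxybenzyl)oxy]hept-4-ene-1,6-diol
Conditions: i-Bu2AlH (5 equiv), CH2Cl2, −78 → 0 °C; aq KNaC4H4O6
Reagents that add atoms: none
Why: Regioselective reductive opening of a p-methoxybenzylidene acetal, in which aluminium binds the less hindered primary oxygen, that C–O bond breaks and hydride quenches the oxocarbenium ion, leaving the PMB ether on the secondary C3 oxygen and the C2 hydroxyl free.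

Step 10
Reactants: 17 (2S,3S,4Z)-3-[(tert-butyldimethylsilyl)oxy]-2,7-bis[(4-methoxybenzyl)oxy]hept-4-ene-1,6-diol
Product: 18 (2R,3S,4Z)-3-[(tert-butyldimethylsilyl)oxy]-2,7-bis[(4-methoxybenzyl)oxy]-6-oxohept-4-enal
Conditions: Dess–Martin periodinane (3 equiv), NaHCO3, CH2Cl2, 0 °C → rt; crude product used at once
Reagents that add atoms: none
Why: Dess–Martin oxidation of both carbinols in one operation under buffered, amine-free conditions, which should keep the (Z)-enone from isomerising and the α-alkoxy aldehyde from epimerising.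

Step 11
Reactants: 18 (2R,3S,4Z)-3-[(tert-butyldimethylsilyl)oxy]-2,7-bis[(4-methoxybenzyl)oxy]-6-oxohept-4-enal
Product: 19 (1S,3R,4S)-4-[(tert-butyldimethylsilyl)oxy]-1-hydroxy-3-[(4-methoxybenzyl)oxy]-1-{[(4-methoxybenzyl)oxy]methyl}cyclohex-5-en-2-one
Conditions: cis-2-(pentafluorophenyl)-5a,10b-dihydro-4H,6H-indeno[2,1-b][1,2,4]triazolo[4,3-d][1,4]oxazin-2-ium tetrafluoroborate (20 mol %, antipode matched to 18), Et3N (20 mol %), toluene (degassed), 23 °C
Reagents that add atoms: none
Why: The triazolylidene set free by Et3N adds to the C2 aldehyde, a proton shift gives the enaminol (Breslow intermediate), its nucleophilic C2 attacks the C1 ketone while the enaminol O–H activates the carbonyl oxygen, and proton transfer with loss of the carbene leaves the C2 ketone and the C1 tertiary alcohol. The closest known reaction type is the carbene-catalysed intramolecular crossed aldehyde–ketone benzoin that gives six-membered tertiary α-ketols, including closures of sugar-derived α-alkoxy aldehydes to inososes. The ring forms by 6-exo-trig attack on the exocyclic C1=O; the (Z)-alkene C5=C6 holds both carbonyl groups on one side, and conjugate attack at C5 is excluded because it would need a four-membered ring. The new stereocenter C1 is controlled by the resident C3 and C4 centres through a half-chair transition state in which C3-OPMB, C4-OTBS and the CH2OPMB arm are pseudo-equatorial, so the carbonyl oxygen lies pseudo-axial on the β face; the catalyst antipode whose indane wall shields the opposite enaminol face should reinforce this, and the matched pairing is assigned by a test reaction. The step needs the aldehyde alone as acyl donor, 1,2-addition and retention of the C3 oxygen: only the aldehyde can form the enaminol, the PMB ether is a poor leaving group for redox elimination, and a weak amine base with an electron-poor N-aryl catalyst should avoid epimerisation at C3 and β-elimination of the C4 silyloxy group. The PMB ether at C7 removes the acidic α-acyloxy ketone hydrogens and the acyl shift to the new tertiary alkoxide that an ester at C7 would allow.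

Step 12
Reactants: 19 (1S,3R,4S)-4-[(tert-butyldimethylsilyl)oxy]-1-hydroxy-3-[(4-methoxybenzyl)oxy]-1-{[(4-methoxybenzyl)oxy]methyl}cyclohex-5-en-2-one
Product: 20 (1S,2S,3S,4S)-4-[(tert-butyldimethylsilyl)oxy]-3-[(4-methoxybenzyl)oxy]-1-{[(4-methoxybenzyl)oxy]methyl}cyclohex-5-ene-1,2-diol
Conditions: NaBH4, MeOH/CH2Cl2, −78 → −40 °C
Reagents that add atoms: none
Why: Borohydride reduction of the ketone, in which the small hydride should add axially from the α face of the half-chair that keeps C3-OPMB, C4-OTBS and the CH2OPMB arm equatorial, anti to the axial C1–O bond (polar Felkin–Anh), to give the equatorial C2 β-alcohol cis to the C1 hydroxyl.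

Step 13
Reactants: 20 (1S,2S,3S,4S)-4-[(tert-butyldimethylsilyl)oxy]-3-[(4-methoxybenzyl)oxy]-1-{[(4-methoxybenzyl)oxy]methyl}cyclohex-5-ene-1,2-diol
Product: 21 tert-butyl{[(3aS,4S,5S,7aS)-4-[(4-methoxybenzyl)oxy]-7a-{[(4-methoxybenzyl)oxy]methyl}-2,2-dimethyl-3a,4,5,7a-tetrahydro-1,3-benzodioxol-5-yl]oxy}dimethylsilane
Conditions: Me2C(OMe)2, pyridinium p-toluenesulfonate (cat.), CH2Cl2, rt
Reagents that add atoms: 2,2-dimethoxypropane, COC(C)(C)OC
Why: Acetonide formation, open only to the cis-1,2-diol, which confirms the C1/C2 relationship and blocks these two hydroxyls before the benzoates are placed.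

Step 14
Reactants: 21 tert-butyl{[(3aS,4S,5S,7aS)-4-[(4-methoxybenzyl)oxy]-7a-{[(4-methoxybenzyl)oxy]methyl}-2,2-dimethyl-3a,4,5,7a-tetrahydro-1,3-benzodioxol-5-yl]oxy}dimethylsilane
Product: 22 (3aS,4S,5S,7aS)-5-[(tert-butyldimethylsilyl)oxy]-7a-(hydroxymethyl)-2,2-dimethyl-3a,4,5,7a-tetrahydro-1,3-benzodioxol-4-ol
Conditions: DDQ (2.6 equiv), CH2Cl2/pH 7 buffer (10:1), 0 °C → rt
Reagents that add atoms: none
Why: Oxidative cleavage of both PMB ethers by electron transfer to DDQ and hydrolysis of the resulting oxocarbenium ions, which should free exactly the C3 and C7 hydroxyls while the silyl ether and the acetonide stay in place.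

Step 15
Reactants: 22 (3aS,4S,5S,7aS)-5-[(tert-butyldimethylsilyl)oxy]-7a-(hydroxymethyl)-2,2-dimethyl-3a,4,5,7a-tetrahydro-1,3-benzodioxol-4-ol
Product: 23 [(3aS,4S,5S,7aS)-4-(benzoyloxy)-5-[(tert-butyldimethylsilyl)oxy]-2,2-dimethyl-3a,4,5,7a-tetrahydro-1,3-benzodioxol-7a-yl]methyl benzoate
Conditions: BzCl (3 equiv), pyridine, 4-(dimethylamino)pyridine (cat.), CH2Cl2, 0 °C → rt
Reagents that add atoms: benzoyl chloride, O=C(Cl)c1ccccc1
Why: Nucleophile-catalysed acylation of the only two free hydroxyls, the primary C7-OH and the secondary C3-OH, places both benzoates in one operation with no selectivity demand.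

Step 16
Reactants: 23 [(3aS,4S,5S,7aS)-4-(benzoyloxy)-5-[(tert-butyldimethylsilyl)oxy]-2,2-dimethyl-3a,4,5,7a-tetrahydro-1,3-benzodioxol-7a-yl]methyl benzoate
Product: 24 [(1S,2S,3R,4S)-3-(benzoyloxy)-1,2,4-trihydroxycyclohex-5-en-1-yl]methyl benzoate (1alpha-benzoyloxymethyl-3alpha-benzoyloxycyclohex-5-en-1beta,2beta,4beta-triol)
Conditions: TFA/H2O (9:1), 0 °C → rt
Reagents that add atoms: none
Why: Acid hydrolysis should remove the acetonide and the allylic silyl ether together, and acid is chosen over base or fluoride because benzoates do not migrate to neighbouring hydroxyls at low pH.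

**Compound list**

1 | diethyl L-tartrate, diethyl (2R,3R)-2,3-dihydroxybutanedioate | CCOC(=O)[C@H](O)[C@@H](O)C(=O)OCC | starting material
2 | diethyl (2R,3R)-2-[(tert-butyldimethylsilyl)oxy]-3-hydroxybutanedioate | CCOC(=O)[C@H](O[Si](C)(C)C(C)(C)C)[C@@H](O)C(=O)OCC | intermediate
3 | ethyl (2R,3S)-2-[(tert-butyldimethylsilyl)oxy]-3,4-dihydroxybutanoate | CCOC(=O)[C@H](O[Si](C)(C)C(C)(C)C)[C@@H](O)CO | intermediate
4 | ethyl (2R)-2-[(tert-butyldimethylsilyl)oxy]-2-[(4S)-2-(4-methoxyphenyl)-1,3-dioxolan-4-yl]acetate | CCOC(=O)[C@H](O[Si](C)(C)C(C)(C)C)[C@@H]1COC(c2ccc(OC)cc2)O1 | intermediate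
5 | dimethyl (1-diazo-2-oxopropyl)phosphonate | CC(=O)C(=[N+]=[N-])P(=O)(OC)OC | starting material
6 | (2R)-2-[(tert-butyldimethylsilyl)oxy]-2-[(4S)-2-(4-methoxyphenyl)-1,3-dioxolan-4-yl]acetaldehyde | O=C[C@H](O[Si](C)(C)C(C)(C)C)[C@@H]1COC(c2ccc(OC)cc2)O1 | intermediate (not isolated)
7 | (4S)-4-[(1S)-1-[(tert-butyldimethylsilyl)oxy]prop-2-yn-1-yl]-2-(4-methoxyphenyl)-1,3-dioxolane | C#C[C@H](O[Si](C)(C)C(C)(C)C)[C@@H]1COC(c2ccc(OC)cc2)O1 | intermediate
8 | allyl alcohol (prop-2-en-1-ol) | C=CCO | starting material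
9 | 4-methoxybenzyl chloride | COc1ccc(CCl)cc1 | starting material
10 | sodium prop-2-en-1-olate | [Na+].[O-]CC=C | intermediate (not isolated)
11 | 1-methoxy-4-[(prop-2-en-1-yloxy)methyl]benzene (allyl 4-methoxybenzyl ether) | C=CCOCc1ccc(OC)cc1 | intermediate
12 | 3-{[(4-methoxybenzyl)oxy]methyl}-1,2,4-trioxolane (ozonide) | COc1ccc(COCC2OCOO2)cc1 | intermediate (not isolated)
13 | 2-[(4-methoxybenzyl)oxy]acetaldehyde | COc1ccc(COCC=O)cc1 | intermediate
14 | lithium (3S)-3-[(tert-butyldimethylsilyl)oxy]-3-[(4S)-2-(4-methoxyphenyl)-1,3-dioxolan-4-yl]prop-1-yn-1-ide | [Li]C#C[C@H](O[Si](C)(C)C(C)(C)C)[C@@H]1COC(c2ccc(OC)cc2)O1 | intermediate (not isolated)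
15 | (5S)-5-[(tert-butyldimethylsilyl)oxy]-1-[(4-methoxybenzyl)oxy]-5-[(4S)-2-(4-methoxyphenyl)-1,3-dioxolan-4-yl]pent-3-yn-2-ol | COc1ccc(COCC(O)C#C[C@H](O[Si](C)(C)C(C)(C)C)[C@@H]2COC(c3ccc(OC)cc3)O2)cc1 | intermediate
16 | (3Z,5S)-5-[(tert-butyldimethylsilyl)oxy]-1-[(4-methoxybenzyl)oxy]-5-[(4S)-2-(4-methoxyphenyl)-1,3-dioxolan-4-yl]pent-3-en-2-ol | COc1ccc(COCC(O)/C=C\[C@H](O[Si](C)(C)C(C)(C)C)[C@@H]2COC(c3ccc(OC)cc3)O2)cc1 | intermediate
17 | (2S,3S,4Z)-3-[(tert-butyldimethylsilyl)oxy]-2,7-bis[(4-methoxybenzyl)oxy]hept-4-ene-1,6-diol | OC[C@H](OCc1ccc(OC)cc1)[C@@H](O[Si](C)(C)C(C)(C)C)/C=C\C(O)COCc1ccc(OC)cc1 | intermediate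
18 | (2R,3S,4Z)-3-[(tert-butyldimethylsilyl)oxy]-2,7-bis[(4-methoxybenzyl)oxy]-6-oxohept-4-enal | O=C[C@H](OCc1ccc(OC)cc1)[C@@H](O[Si](C)(C)C(C)(C)C)/C=C\C(=O)COCc1ccc(OC)cc1 | intermediate
19 | (1S,3R,4S)-4-[(tert-butyldimethylsilyl)oxy]-1-hydroxy-3-[(4-methoxybenzyl)oxy]-1-{[(4-methoxybenzyl)oxy]methyl}cyclohex-5-en-2-one | O=C1[C@H](OCc2ccc(OC)cc2)[C@@H](O[Si](C)(C)C(C)(C)C)C=C[C@]1(O)COCc1ccc(OC)cc1 | intermediate
20 | (1S,2S,3S,4S)-4-[(tert-butyldimethylsilyl)oxy]-3-[(4-methoxybenzyl)oxy]-1-{[(4-methoxybenzyl)oxy]methyl}cyclohex-5-ene-1,2-diol | COc1ccc(COC[C@@]2(O)C=C[C@H](O[Si](C)(C)C(C)(C)C)[C@@H](OCc3ccc(OC)cc3)[C@@H]2O)cc1 | intermediate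
21 | tert-butyl{[(3aS,4S,5S,7aS)-4-[(4-methoxybenzyl)oxy]-7a-{[(4-methoxybenzyl)oxy]methyl}-2,2-dimethyl-3a,4,5,7a-tetrahydro-1,3-benzodioxol-5-yl]oxy}dimethylsilane (C1/C2 acetonide of 20) | COc1ccc(COC[C@@]2(O3)C=C[C@H](O[Si](C)(C)C(C)(C)C)[C@@H](OCc4ccc(OC)cc4)[C@@H]2OC3(C)C)cc1 | intermediate
22 | (3aS,4S,5S,7aS)-5-[(tert-butyldimethylsilyl)oxy]-7a-(hydroxymethyl)-2,2-dimethyl-3a,4,5,7a-tetrahydro-1,3-benzodioxol-4-ol | OC[C@@]1(O2)C=C[C@H](O[Si](C)(C)C(C)(C)C)[C@@H](O)[C@@H]1OC2(C)C | intermediate
23 | [(3aS,4S,5S,7aS)-4-(benzoyloxy)-5-[(tert-butyldimethylsilyl)oxy]-2,2-dimethyl-3a,4,5,7a-tetrahydro-1,3-benzodioxol-7a-yl]methyl benzoate | O=C(OC[C@@]1(O2)C=C[C@H](O[Si](C)(C)C(C)(C)C)[C@@H](OC(=O)c3ccccc3)[C@@H]1OC2(C)C)c1ccccc1 | intermediate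
24 | [(1S,2S,3R,4S)-3-(benzoyloxy)-1,2,4-trihydroxycyclohex-5-en-1-yl]methyl benzoate | O=C(OC[C@@]1(O)C=C[C@H](O)[C@@H](OC(=O)c2ccccc2)[C@@H]1O)c1ccccc1 | target

**Step count.** Total: 16 steps. Longest linear sequence: 14 steps (steps 1–4 and 7–16, from diethyl L-tartrate); the aldehyde branch (steps 5 and 6) joins in step 7.

**Steps most likely to fail**

Step 11 (key step). Reversible conjugate addition of the carbene or the amine to the enone may isomerise C5=C6 to the (E)-geometry, from which no ring can form. Closure may also take the wrong face of the C1 ketone, or base may trigger loss of the C4 silyloxy group through the C3 enolate. The fallback replaces the umpolung closure by a reductive pinacol cyclisation. It sets out from 18 and comes back to the route at 20, passing over 19. SmI2 (divalent samarium, 2.5 equiv) with t-BuOH in THF at −78 °C should reduce both carbonyl groups to ketyls that couple inside a samarium-bridged chelate. This is a known way to close 1,6-dicarbonyl compounds to cis-cyclohexane-1,2-diols that lie anti to a neighbouring alkoxy group. Coupling at C1 is the only ring-forming mode, and the cis diol anti to C3-OPMB is 20. No new compound arises (F0).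

Step 10. The half-oxidised hydroxy aldehyde may close to a seven-membered lactol and be oxidised on to a lactone. The (Z)-enone may also isomerise, or the α-alkoxy aldehyde epimerise, during work-up. The fallback carries out the oxidation before the alkene exists. It sets out from 15 and comes back at 18. i-Bu2AlH in CH2Cl2 (−78 → 0 °C) opens the acetal of 15 to the alkyne diol (2S,3S)-3-[(tert-butyldimethylsilyl)oxy]-2,7-bis[(4-methoxybenzyl)oxy]hept-4-yne-1,6-diol F1. Dess–Martin periodinane then gives the ynone aldehyde (2R,3S)-3-[(tert-butyldimethylsilyl)oxy]-2,7-bis[(4-methoxybenzyl)oxy]-6-oxohept-4-ynal F2, in which the linear alkyne can neither isomerise nor allow a lactol. Semihydrogenation over Pd/CaCO3–Pb(OAc)2 with quinoline should deliver 18 under neutral conditions directly before the key step.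

Step 4. The ester may be over-reduced to the alcohol, and the α-silyloxy aldehyde may epimerise or lose its β-oxygen in basic methanol. The fallback uses a Corey–Fuchs sequence in place of the diazophosphonate homologation. It sets out from 4 and comes back at 14, and so at 15. LiBH4 in THF reduces 4 to the alcohol (2S)-2-[(tert-butyldimethylsilyl)oxy]-2-[(4S)-2-(4-methoxyphenyl)-1,3-dioxolan-4-yl]ethan-1-ol F3. Parikh–Doering oxidation (SO3·pyridine, DMSO, i-Pr2NEt) gives aldehyde 6, now isolated. CBr4/PPh3 with Et3N converts 6 into the dibromoalkene (4S)-4-[(1S)-3,3-dibromo-1-[(tert-butyldimethylsilyl)oxy]prop-2-en-1-yl]-2-(4-methoxyphenyl)-1,3-dioxolane F4. n-BuLi (2.1 equiv) in THF at −78 °C turns F4 into lithium acetylide 14 by elimination and bromine–lithium exchange, and 14 is trapped with 13 as in step 7.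

**Further compounds**

F0 | step 11 | none | none
F1 | step 10 | (2S,3S)-3-[(tert-butyldimethylsilyl)oxy]-2,7-bis[(4-methoxybenzyl)oxy]hept-4-yne-1,6-diol | OC[C@H](OCc1ccc(OC)cc1)[C@@H](O[Si](C)(C)C(C)(C)C)C#CC(O)COCc1ccc(OC)cc1
F2 | step 10 | (2R,3S)-3-[(tert-butyldimethylsilyl)oxy]-2,7-bis[(4-methoxybenzyl)oxy]-6-oxohept-4-ynal | O=C[C@H](OCc1ccc(OC)cc1)[C@@H](O[Si](C)(C)C(C)(C)C)C#CC(=O)COCc1ccc(OC)cc1
F3 | step 4 | (2S)-2-[(tert-butyldimethylsilyl)oxy]-2-[(4S)-2-(4-methoxyphenyl)-1,3-dioxolan-4-yl]ethan-1-ol | OC[C@H](O[Si](C)(C)C(C)(C)C)[C@@H]1COC(c2ccc(OC)cc2)O1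
F4 | step 4 | (4S)-4-[(1S)-3,3-dibromo-1-[(tert-butyldimethylsilyl)oxy]prop-2-en-1-yl]-2-(4-methoxyphenyl)-1,3-dioxolane | BrC(Br)=C[C@H](O[Si](C)(C)C(C)(C)C)[C@@H]1COC(c2ccc(OC)cc2)O1
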